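The eight-membered ring is cut at C1–C2 (acetoxy carbon to ring CH2) and at C4–C5 (the cyclopropane bond shared with that ring). C1 and C5 sit 1,5 across the butenolide edge C8–C7=C6, so one oxygen, the later acetate oxygen, ties them into a lactone-fused 2-hydroxy-3,4-dihydro-2H-pyran: C1 a lactol, C5 a vinylogous-carbonate carbon. In one Me3SiOTf operation 2-methylene-1,3-bis(trimethylsilyl)propane adds to C1 (Hosomi–Sakurai) and closes on C5 (Sakurai–Prins), giving an oxygen-bridged cyclooctane. Lactone-enolate β-elimination later opens the bridge to the C4=C5 alkene, which takes the hydroxyl-directed cyclopropane methylene.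

Key step: step 5

Remark on labels: C1 = CH–OAc, C2 = ring CH2, C3 = CHMe, C4 and C5 = cyclopropane CH (C5 on the butenolide), C6 and C7 = butenolide α- and β-carbon, C8 = ring CH with the side chain, C10 = lactone C=O, C11 = OCH2, C12 = cyclopropane CH2; side chain C1′ (CHMe) to C5′ (CMe2).

Remark on the chemistry: C6 and C7 are temporary stereocentres (both become sp2 in step 9); they are carried as mixtures and are left undefined in the SMILES of 5–16, F1 and F2.

Remark on the chemistry: the sense of induction of SAMP at C8 is taken from the established azaenolate model (carbonyl carbon, new substituent and old substituent arranged as in (S)-4-methylheptan-3-one made from pentan-3-one).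

Step 1
Reactants: 1 (R)-citronellal; 2 SAMP
Product: 3 (E)-SAMP hydrazone of (R)-citronellal
Conditions: CH2Cl2, MgSO4, 0 °C to rt
Reagents that add atoms: none
Why: Hydrazone formation from an aldehyde and a 1,1-dialkylhydrazine is fast and clean, gives the (E)-hydrazone, installs the auxiliary and masks the aldehyde without touching the C1′ stereocentre taken from the chiral pool.

Step 2
Reactants: 3 (E)-SAMP hydrazone of (R)-citronellal; 4 furan-2(5H)-one
Product: 5 Michael adduct (β-substituted γ-butyrolactone hydrazone)
Conditions: LiN(iPr)2, THF, 0 °C; then 4, −78 °C; AcOH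
Reagents that add atoms: none
Why: Enders SAMP-hydrazone Michael addition, in which the chelated lithium azaenolate should add 1,4 to the butenolide at −78 °C faster than it deprotonates it and the auxiliary shields one face, so that C8 is set as (S) by auxiliary control while the lactone carbon C7 is a temporary centre.

Step 3
Reactants: 5 Michael adduct
Product: 7 lactone-fused lactol (2-hydroxy-3,4-dihydro-2H-pyran), via hydroxymethylene lactone hydrazone 6 (not isolated)
Conditions: NaH, HCO2Et, THF, 0 °C to rt; then sat. aq. (CO2H)2, Et2O, rt
Reagents that add atoms: ethyl formate, CCOC=O; water, O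
Why: Crossed Claisen formylation of the lactone α-CH2 (far more acidic than the hydrazone α-CH) should give the hydroxymethylene lactone, and mild biphasic oxalic acid cleavage of the hydrazone (no epimerisation at C8, alkene untouched) frees the C1 aldehyde, which the enol traps as the six-membered lactol as in iridoid aglycones.

Step 4
Reactants: 8 3-chloro-2-(chloromethyl)prop-1-ene
Product: 9 2-methylene-1,3-bis(trimethylsilyl)propane
Conditions: Mg, Me3SiCl, THF, reflux
Reagents that add atoms: chlorotrimethylsilane, C[Si](C)(C)Cl
Why: In situ Grignard (Barbier-type) silylation of both allylic chlorides is the standard way to this bis(allylsilane) conjunctive reagent.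

Step 5
Reactants: 7 lactone-fused lactol; 9 2-methylene-1,3-bis(trimethylsilyl)propane
Product: 11 3-methylene-9-oxabicyclo[3.3.1]nonane fused to the γ-lactone, via C1-allylated dihydropyran allylsilane 10 (not isolated)
Conditions: 9 (3 equiv), Me3SiOTf (2.2 equiv), 2,6-di-tert-butyl-4-methylpyridine, CH2Cl2, −78 to −20 °C; aq. NaHCO3
Reagents that add atoms: none
Why: Me3SiOTf silylates and ionises lactol 7 to the cyclic oxocarbenium ion at C1, one terminus of 9 attacks it in an SE2′ Hosomi–Sakurai reaction to give the new 2-substituted allylsilane 10, and Me3SiOTf then O-silylates the lactone carbonyl of the vinylogous carbonate so that C5 becomes an oxocarbenium carbon on which the second allylsilane terminus closes with loss of the second silyl group. The closest known reaction types are the [3+n] annulation of 2-methylene-1,3-bis(silyl)propanes with bis-electrophiles and the silyl triflate mediated Sakurai–Prins cyclisation of vinylogous carbonates to 2,6-cis-tetrahydropyrans. The one ring closed is the tetrahydropyran O–C1–C2–C3–C4–C5, by a chair-like 6-endo-trig attack of C4 on the endocyclic C5=O+ bond, and this closure also completes the eight-membered carbocycle C1–C8 as a 9-oxabicyclo[3.3.1]nonane. C1 is set by attack anti to the branched side chain on the adjacent C8 of the flattened dihydropyranyl cation (substrate control), C5 follows from the tether because C4 can only reach the pyran face on which C2 sits, and C6 is a temporary centre formed by protonation of the silyl ketene acetal on work-up. The step needs the lactol to ionise before the vinylogous carbonate (the anomeric leaving group is lost far more easily), γ-attack of each allylsilane (inherent in SE2′) and capture of the C1 cation by 9 before the trisubstituted side-chain alkene can add to it, which the excess of this far more nucleophilic doubly β-silyl-stabilised alkene at −78 °C should secure.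

Step 6
Reactants: 11 3-methylene-9-oxabicyclo[3.3.1]nonane lactone
Product: 12 endo-3-methyl-9-oxabicyclo[3.3.1]nonane lactone
Conditions: H2 (1 atm), RhCl(PPh3)3 (5 mol %), benzene, rt
Reagents that add atoms: none
Why: Homogeneous hydrogenation with Wilkinson's catalyst should reduce only the 1,1-disubstituted exocyclic alkene (the trisubstituted side-chain alkene is inert) and deliver hydrogen to the open exo face of C3, the endo face being blocked by C7 and the lactone, which places the methyl group endo, that is trans to the oxygen bridge as C3 requires.

Step 7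
Reactants: 12 endo-3-methyl-9-oxabicyclo[3.3.1]nonane lactone
Product: 14 (4Z)-cyclooctenol with β,γ-unsaturated lactone, via ring-opened alkylidene lactone 13 (not isolated)
Conditions: LiN(iPr)2 (3.2 equiv), THF, −78 to −30 °C; then AcOH, −78 °C
Reagents that add atoms: none
Why: The lactone enolate should expel the β-alkoxide (E1cB, retro-oxa-Michael) to open the oxygen bridge and free the C1 alkoxide, the excess amide base then removes the γ-proton at C4 of alkylidene lactone 13, and kinetic α-protonation of the extended enolate gives the deconjugated lactone with the C4=C5 alkene, which is necessarily cis in the eight-membered ring.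

Step 8
Reactants: 14 (4Z)-cyclooctenol with β,γ-unsaturated lactone
Product: 15 cyclopropane-fused hydroxy lactone
Conditions: Et2Zn, CH2I2, CH2Cl2, 0 °C
Reagents that add atoms: diiodomethane, ICI
Why: In this Furukawa-modified Simmons–Smith cyclopropanation the zinc alkoxide at C1, whose oxygen was bonded to C5 until step 7, should deliver the carbenoid across the ring to the cis C4=C5 alkene on its own face (also the face anti to the C3 methyl), which sets C4 and C5 with C12 cis to the C1 oxygen and stereospecifically cis-fused, while the undirected trisubstituted alkene reacts much more slowly.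

Step 9
Reactants: 15 cyclopropane-fused hydroxy lactone
Product: 17 hydroxy butenolide (desacetyl acetoxycrenulide), via α-phenylseleno lactone 16 (not isolated)
Conditions: LiN(iPr)2 (2.2 equiv), THF, −78 °C; PhSeBr; then H2O2, pyridine, CH2Cl2, 0 °C to rt
Reagents that add atoms: benzeneselenenyl bromide, Br[Se]c1ccccc1 (its atoms are carried only in 16)
Why: α-Selenenylation of the lactone lithium enolate anti to the C8-bearing substituent on C7 places selenium syn to H7, and the selenoxide should undergo syn-elimination toward C7 only (elimination toward the cyclopropane carbon C5 would give an alkylidenecyclopropane), so the C6=C7 butenolide forms and both temporary stereocentres disappear.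

Step 10
Reactants: 17 hydroxy butenolide
Product: 18 acetoxycrenulide
Conditions: Ac2O, pyridine, DMAP (cat.), CH2Cl2, rt
Reagents that add atoms: acetic anhydride, CC(=O)OC(C)=O
Why: DMAP-catalysed acetylation of the secondary C1 alcohol is a routine esterification that leaves butenolide, cyclopropane and side-chain alkene untouched.

Step 11
Reactants: 18 acetoxycrenulide
Product: 19 target hydroperoxide
Conditions: O2, hν (visible), tetraphenylporphyrin (cat.), CH2Cl2, 0 °C; chromatography
Reagents that add atoms: dioxygen, O=O
Why: In the Schenck ene reaction singlet oxygen should attack only the electron-rich trisubstituted side-chain alkene (the tetrasubstituted butenolide alkene is electron-poor), and abstraction of an allylic hydrogen from C3′ places the hydroperoxy group on C5′ and moves the alkene to the (E)-C3′=C4′ position, the product being separated from the secondary hydroperoxide that arises by abstraction from a methyl group.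

Compound list
1 | (R)-citronellal, (3R)-3,7-dimethyloct-6-enal | O=CC[C@H](C)CCC=C(C)C | starting material
2 | SAMP, (S)-1-amino-2-(methoxymethyl)pyrrolidine | COC[C@@H]1CCCN1N | starting material
3 | (E)-SAMP hydrazone of (R)-citronellal | COC[C@@H]1CCCN1/N=C/C[C@H](C)CCC=C(C)C | intermediate
4 | furan-2(5H)-one | O=C1OCC=C1 | starting material
5 | SAMP hydrazone of (2S,3R)-3,7-dimethyl-2-(5-oxotetrahydrofuran-3-yl)oct-6-enal (C8 S, C7 undefined) | COC[C@@H]1CCCN1/N=C/[C@H](C2COC(=O)C2)[C@H](C)CCC=C(C)C | intermediate
6 | SAMP hydrazone of (2S,3R)-2-[4-(hydroxymethylene)-5-oxotetrahydrofuran-3-yl]-3,7-dimethyloct-6-enal | COC[C@@H]1CCCN1/N=C/[C@H](C2COC(=O)C2=CO)[C@H](C)CCC=C(C)C | intermediate (not isolated)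
7 | lactol: 6-hydroxy-7-[(2R)-6-methylhept-5-en-2-yl]-1,6,7,7a-tetrahydro-3H-furo[3,4-c]pyran-3-one (C8 S, anomeric mixture; C1 lactol, C5=C6 enol ether) | OC1OC=C2C(=O)OCC2[C@@H]1[C@H](C)CCC=C(C)C | intermediate
8 | 3-chloro-2-(chloromethyl)prop-1-ene | C=C(CCl)CCl | starting material
9 | 2-methylene-1,3-bis(trimethylsilyl)propane | C=C(C[Si](C)(C)C)C[Si](C)(C)C | intermediate
10 | analogue of 7 with the C1 hydroxyl replaced by a 2-[(trimethylsilyl)methyl]prop-2-en-1-yl group, new C1–C2 bond trans to the C8 side chain | C=C(C[Si](C)(C)C)C[C@H]1OC=C2C(=O)OCC2[C@@H]1[C@H](C)CCC=C(C)C | intermediate (not isolated)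
11 | 3-methylene-9-oxabicyclo[3.3.1]nonane (C1–C8, oxygen bridging C1 and C5) fused at C6–C7 to the γ-lactone C6–C10(=O)–O–C11–C7, side chain on C8 on the face of the oxygen bridge | C=C1C[C@H]2O[C@@H](C1)C3C(=O)OCC3[C@@H]2[C@H](C)CCC=C(C)C | intermediate
12 | 3-methyl analogue of 11, methyl endo (trans to the oxygen bridge) | C[C@@H]1C[C@H]2O[C@@H](C1)C3C(=O)OCC3[C@@H]2[C@H](C)CCC=C(C)C | intermediate
13 | ring-opened cyclooctane with free C1–OH and (Z)-C5=C6 alkylidene lactone | O[C@@H]1C[C@@H](C)C/C=C2/C(=O)OCC2[C@@H]1[C@H](C)CCC=C(C)C | intermediate (not isolated)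
14 | (4Z)-cyclooctene with C1–OH, C3 methyl trans to OH, C8 side chain cis to OH, lactone fused at C6–C7 (C6–H) | O[C@@H]1C[C@@H](C)/C=C\C2C(=O)OCC2[C@@H]1[C@H](C)CCC=C(C)C | intermediate
15 | cis-fused bicyclo[6.1.0]nonane hydroxy lactone, C12 cis to C1–OH | O[C@@H]1C[C@@H](C)[C@@H]2C[C@@H]2C2C(=O)OCC2[C@@H]1[C@H](C)CCC=C(C)C | intermediate
16 | C6-phenylseleno derivative of 15 | O[C@@H]1C[C@@H](C)[C@@H]2C[C@@H]2C2([Se]c3ccccc3)C(=O)OCC2[C@@H]1[C@H](C)CCC=C(C)C | intermediate (not isolated)
17 | desacetyl acetoxycrenulide (C1–OH, C6=C7 butenolide) | O[C@@H]1C[C@@H](C)[C@@H]2C[C@@H]2C2=C(COC2=O)[C@@H]1[C@H](C)CCC=C(C)C | intermediate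
18 | acetoxycrenulide | CC(=O)O[C@@H]1C[C@@H](C)[C@@H]2C[C@@H]2C2=C(COC2=O)[C@@H]1[C@H](C)CCC=C(C)C | intermediate
19 | target: (E)-C3′=C4′, C5′-hydroperoxide of acetoxycrenulide, (1R,3R,4S,5S,8S,1′R) in the labels used here | CC(=O)O[C@@H]1C[C@@H](C)[C@@H]2C[C@@H]2C2=C(COC2=O)[C@@H]1[C@H](C)C/C=C/C(C)(C)OO | target

Total step count: 11. Longest linear sequence: 10 steps (steps 1–3 and 5–11).

Steps most likely to fail

Step 5. The side-chain alkene may close onto the C1 oxocarbenium ion in a Prins reaction (the citronellal-to-isopulegol pathway), or facial selectivity at C1 may be low. The fallback sets out from 7 and comes back at 11, and generates no cation at C1. The sodium salt of 7 (NaH, THF; the lactol opens to the C1 aldehyde and the formyl-lactone enolate) is allylated at −78 °C with B-[2-(trimethylsilylmethyl)allyl]diisopinocampheylborane, prepared in situ from [2-(trimethylsilylmethyl)allyl]magnesium chloride and the Ipc2BOMe enantiomer that delivers the (1R) carbinol (Brown allylboration, reagent control). Ethanolamine work-up gives hydroxy allylsilane F1. Me3SiOTf in Et2O at −78 °C then closes the tetrahydropyran by intramolecular Sakurai cyclisation of the C1 hydroxyl and the allylsilane onto the C5 formyl carbon (pyran annulation), which gives 11.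

Step 7. Reconjugation may occur: γ-protonation of the extended enolate, or base-induced isomerisation of 14, returns the alkylidene lactone, which recloses to 12 by oxa-Michael addition. The fallback sets out from 12 and comes back at 17; it introduces the butenolide double bond first and uses it to open the bridge. The enolate of 12 is generated with LiN(iPr)2 at −100 °C in the presence of PhSeBr to give bridged α-phenylseleno lactone F2. Its selenoxide (H2O2) eliminates away from the oxygen-bearing C5 to give bridged butenolide F3. LiN(SiMe3)2 (2.5 equiv) deprotonates C11, the resulting 2-oxidofuran expels the C5 alkoxide, and a second deprotonation at C4 followed by protonation at C11 on work-up gives hydroxy dienyl butenolide F4, which cannot reclose because C5 is no longer electrophilic. Hydroxyl-directed Simmons–Smith cyclopropanation (Et2Zn, CH2I2) of its C4=C5 alkene gives 17, so steps 8 and 9 are bypassed.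

Step 11. Regioselectivity of hydrogen abstraction in the ene reaction (methyl versus C3′ methylene) may be poor, lowering the share of the tertiary hydroperoxide. The fallback sets out from 18 and comes back at 19. Cross-metathesis of the trisubstituted alkene of 18 with 2-methylbut-3-en-2-ol using (H2IMes)(PCy3)Cl2Ru=CHPh (second-generation Grubbs catalyst) gives (E)-configured tertiary allylic alcohol F5. Acid-catalysed perhydrolysis (50% aq. H2O2, cat. H2SO4, Et2O, 0 °C) through the tertiary allylic cation then gives 19.

Further compounds
F1 | step 5 | hydroxy allylsilane: (1R)-carbinol bearing the 2-[(trimethylsilyl)methyl]allyl group at C1 and the hydroxymethylene lactone at C8 | C=C(C[Si](C)(C)C)C[C@@H](O)[C@H](C1COC(=O)C1=CO)[C@H](C)CCC=C(C)C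
F2 | step 7 | C6-phenylseleno derivative of 12 | C[C@@H]1C[C@H]2O[C@@H](C1)C3([Se]c4ccccc4)C(=O)OCC3[C@@H]2[C@H](C)CCC=C(C)C
F3 | step 7 | oxygen-bridged butenolide (C6=C7) derived from 12 | C[C@@H]1C[C@H]2O[C@@H](C1)C3=C(COC3=O)[C@@H]2[C@H](C)CCC=C(C)C
F4 | step 7 | (4Z)-cyclooctenol with C6=C7 butenolide (hydroxy dienyl butenolide) | O[C@@H]1C[C@@H](C)/C=C\C2=C(COC2=O)[C@@H]1[C@H](C)CCC=C(C)C
F5 | step 11 | (E)-C3′=C4′ tertiary C5′ alcohol of acetoxycrenulide | CC(=O)O[C@@H]1C[C@@H](C)[C@@H]2C[C@@H]2C2=C(COC2=O)[C@@H]1[C@H](C)C/C=C/C(C)(C)O
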